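The target is an ester of two mirror-image hydroheptelidic acid units, so one racemic monomer synthesis, resolved once, supplies both halves. Each unit is disconnected in its seven-membered lactone ring, where O2–C3H2–C4(CO2R)=C5H is an allyl unit held between the ring oxygen and the cyclohexane ring-fusion carbon C5a. A retro-Claisen [3,3] shift of a vinylcyclopropyl aldehyde forms the O2–C3 bond, cleaves the cyclopropane and closes the 2,5-dihydrooxepine ring in one operation. Its precursor is a bicyclo[4.1.0]heptane with the formyl group on ring-fusion carbon C1, a cis (exo) tert-butyl acrylate unit on C7, a spiro acetonide at C2 and isopropyl at C5.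

Key step: step 10

Remark: in the target the acyl unit has the (5aS,6R,9S,9aS) configuration (2-benzoxepine numbering) and the alkoxy unit is its mirror image (5aR,6S,9R,9aR); compounds 2, 4, 5, 9 and 12–19 are therefore racemates, and their SMILES show the enantiomer that leads to the acyl unit.
Assumption: the enantiomers of lactone 19 separate on a polysaccharide chiral stationary phase, and the antipodes are assigned by correlating acid 22 with the natural monomer, hydroheptelidic acid.

Step 1
Reactants: 1 4-isopropylcyclohexanone
Product: 2 rac-4-isopropylcyclohex-2-en-1-one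
Conditions: Pd(O2CCF3)2 (5 mol%), Me2SO (10 mol%), O2 (1 atm), AcOH, 80 °C
Reagents that add atoms: none
Why: Palladium-catalysed aerobic α,β-dehydrogenation of a cyclohexanone (palladium enolate, β-hydride elimination) should stop at the enone; the two enantiotopic sides react alike, which gives the racemate that the two mirror-image halves require.

Step 2
Reactants: 2 rac-4-isopropylcyclohex-2-en-1-one; 3 formaldehyde
Product: 4 rac-2-(hydroxymethyl)-4-isopropylcyclohex-2-en-1-one
Conditions: 37% aq. CH2O, DMAP (0.3 equiv), THF, rt
Reagents that add atoms: formaldehyde, C=O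
Why: Morita–Baylis–Hillman reaction: DMAP adds reversibly to C3, the enolate is hydroxymethylated at C2 and DMAP is expelled; C4 is not touched.

Step 3
Reactants: 4 rac-2-(hydroxymethyl)-4-isopropylcyclohex-2-en-1-one
Product: 5 rac-2-[(tert-butyldimethylsilyloxy)methyl]-4-isopropylcyclohex-2-en-1-one
Conditions: TBSCl, imidazole, CH2Cl2, 0 °C to rt
Reagents that add atoms: tert-butyldimethylsilyl chloride, CC(C)(C)[Si](C)(C)Cl
Why: Standard silylation of a primary alcohol; the silyl ether prevents oxa-Michael addition to the acrylate and retro-aldol loss of formaldehyde in the basic steps that follow.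

Step 4
Reactants: 5 rac-silyl ether enone; 6 tert-butyl 2-(bromomethyl)acrylate
Product: 9 rac-tert-butyl 2-{1-[(tert-butyldimethylsilyloxy)methyl]-5-isopropyl-2-oxobicyclo[4.1.0]heptan-7-yl}acrylate (cyclopropane trans to isopropyl; acrylate exo), via sulfonium bromide 7 (not isolated), via sulfonium ylide 8 (not isolated)
Conditions: 6, tetrahydrothiophene, MeCN, rt; then 5, Cs2CO3, rt
Reagents that add atoms: tert-butyl 2-(bromomethyl)acrylate, C=C(CBr)C(=O)OC(C)(C)C
Why: Michael-initiated ring closure of an allylic sulfonium ylide (Corey–Chaykovsky-type vinylcyclopropanation): the ylide carbon adds to C3 of the enone on the face opposite the C4 isopropyl group, and the enolate then displaces tetrahydrothiophene (3-exo-tet) with the bulky acrylate turned away from the six-membered ring, so the acrylate should end up exo, cis to CH2OSi.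

Step 5
Reactants: 9 rac-cyclopropyl ketone; 10 (chloromethyl)(isopropoxy)dimethylsilane
Product: 12 rac-tertiary alcohol bearing CH2SiMe2(O-i-Pr) at C2 (OH cis to C7), via Grignard reagent 11 (not isolated)
Conditions: 10, Mg, THF; then CeCl3, 9, THF, −78 to 0 °C; aq. NH4Cl
Reagents that add atoms: (isopropoxydimethylsilyl)methylmagnesium chloride, CC(C)O[Si](C)(C)C[Mg]Cl
Why: 1,2-Addition of Tamao's hydroxymethyl-anion equivalent as its weakly basic organocerium form, which should attack the ketone faster than the hindered tert-butyl acrylate; the C1–C7 bond nearly eclipses the approach from the cyclopropane face, so the nucleophile enters anti to the cyclopropane and the new CH2 lies trans to C7.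

Step 6
Reactants: 12 rac-β-hydroxysilane
Product: 13 rac-diol with C2(OH)(CH2OH)
Conditions: 30% H2O2, KF, KHCO3, THF/MeOH, rt
Reagents that add atoms: hydrogen peroxide, OO
Why: Tamao–Kumada oxidation: the fluoride-activated alkoxysilane undergoes a peroxide-induced shift of carbon from silicon to oxygen with retention, which unveils the primary alcohol without touching the tertiary centre.

Step 7
Reactants: 13 rac-diol
Product: 14 rac-spiro acetonide (C1 CH2OTBS)
Conditions: 2-methoxypropene, pyridinium tosylate (cat.), CH2Cl2, 0 °C
Reagents that add atoms: 2-methoxypropene, COC(C)=C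
Why: Acetonide formation by acid-catalysed addition of the primary hydroxyl to the enol ether and closure of the five-membered dioxolane by the tertiary hydroxyl; the weak acid should not ionise the cyclopropylcarbinyl C–O bond.

Step 8
Reactants: 14 rac-silyl ether acetonide
Product: 15 rac-primary alcohol (C1 CH2OH)
Conditions: HF·pyridine, pyridine, THF, 0 °C to rt
Reagents that add atoms: none
Why: Fluoride cleavage of a primary silyl ether under buffered acidic conditions, so that no alkoxide forms that could add to the cis acrylate.

Step 9
Reactants: 15 rac-primary alcohol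
Product: 16 rac-aldehyde (C1 CHO; SMILES of the required retro-Claisen precursor)
Conditions: Dess–Martin periodinane, NaHCO3, CH2Cl2, 0 °C
Reagents that add atoms: none
Why: Dess–Martin oxidation of a neopentyl-type primary alcohol under buffered neutral conditions; the quaternary C1 cannot epimerise.

Step 10
Reactants: 16 rac-vinylcyclopropyl aldehyde
Product: 17 rac-fused 2,5-dihydrooxepine
Conditions: PhMe, 80 °C
Reagents that add atoms: none
Why: A concerted, suprafacial [3,3] sigmatropic shift (retro-Claisen, a hetero-Cope process) passes through a boat-like transition state in which the formyl C=O and the acrylate C=CH2 are the two π components and the C1–C7 cyclopropane bond is the σ component, so the O–CH2 bond forms while C1–C7 breaks and the π bonds move to C1=CH–O and C7=C(CO2tBu). The closest known reaction type is the retro-Claisen rearrangement of cis-2-vinylcyclopropanecarbaldehydes to 2,5-dihydrooxepines. The seven-membered ring is closed pericyclically, by bonding of the carbonyl oxygen to the terminal vinyl carbon across the six-atom array as the three-membered ring opens (a four-atom ring expansion), not by an ionic exo or endo cyclisation. No stereocentre is created: C1 and C7 become sp2 and C6 (later C5a) keeps its configuration. The step needs formyl and vinyl cis on the cyclopropane, which the exo-selective ring closure of step 4 provides, and its regiochemistry is fixed because only the C1–C7 bond lies between the two π systems. The shift should be driven by loss of cyclopropane strain, relief of crowding at quaternary C1 and formation of a trisubstituted conjugated enoate, and any aldehyde left at equilibrium is drained by the oxidation of step 11.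

Step 11
Reactants: 17 rac-dihydrooxepine
Product: 18 rac-cis-fused lactone (formed together with its trans-fused epimer 19)
Conditions: [C5H5NH][CrO3Cl], NaOAc, 4 Å molecular sieves, CH2Cl2, rt
Reagents that add atoms: pyridinium chlorochromate, [O-][Cr](=O)(=O)Cl.c1cc[nH+]cc1
Why: Chlorochromate oxidation of a cyclic enol ether to the lactone (protonation at the β-carbon, chromate addition to the oxocarbenium ion, collapse of the chromate ester), buffered to spare the acetonide; the proton reaches C9a under kinetic control, so the cis-fused epimer from equatorial protonation is expected beside 19, and the mixture is carried on.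

Step 12
Reactants: 18 rac-cis-fused lactone (with any 19 already present)
Product: 19 rac-trans-fused lactone
Conditions: DBU, PhMe, 60 °C
Reagents that add atoms: none
Why: Base-mediated epimerisation α to the lactone carbonyl under thermodynamic control should converge on the trans-fused lactone, in which both ring-fusion bonds are equatorial; β-elimination of the acetonide oxygen is disfavoured because the C9–O bond is equatorial and orthogonal to the enolate π system.

Step 13
Reactants: 19 rac-trans-fused lactone
Product: 20 (6R)-enantiomer of 19; 21 (6S)-enantiomer of 19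
Conditions: preparative HPLC, amylose tris(3,5-dimethylphenylcarbamate) phase, hexane/i-PrOH
Reagents that add atoms: none
Why: Chromatographic resolution of enantiomers at the last intermediate common to both halves; both antipodes are used, so nothing is discarded, and the absolute configuration of each half is fixed here.

Step 14
Reactants: 20 (6R)-lactone
Product: 22 hydroheptelidic acid, (5aS,6R,9S,9aS)
Conditions: CF3CO2H/H2O (9:1), CH2Cl2, 0 °C to rt
Reagents that add atoms: none
Why: Acidolysis cleaves the tert-butyl ester through the tert-butyl cation and hydrolyses the acetonide; the lactone and the enoate are stable to acid.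

Step 15
Reactants: 22 hydroheptelidic acid
Product: 23 acetonide acid (acyl partner)
Conditions: Me2C(OMe)2, pyridinium tosylate (cat.), acetone, rt
Reagents that add atoms: 2,2-dimethoxypropane, COC(C)(C)OC
Why: Transketalisation re-forms the five-membered dioxolane on the 1,2-diol and masks the primary hydroxyl, while the carboxylic acid stays free under this weak acid.

Step 16
Reactants: 21 (6S)-lactone
Product: 24 tert-butyl ester diol, (5aR,6S,9R,9aR) (alkoxy partner)
Conditions: AcOH/THF/H2O (3:1:1), 40 °C
Reagents that add atoms: none
Why: Mild aqueous acid hydrolyses the acetonide selectively; the tert-butyl ester needs strong acid and the lactone is not opened.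

Step 17
Reactants: 23 acetonide acid; 24 tert-butyl ester diol
Product: 25 protected heterochiral ester
Conditions: 2-methyl-6-nitrobenzoic anhydride, DMAP (cat.), Et3N, CH2Cl2, rt
Reagents that add atoms: none
Why: Shiina esterification (mixed anhydride, acyl transfer by DMAP) acylates only the primary hydroxyl of 24, the tertiary one being inert; no stereocentre is involved, and the pairing of opposite antipodes is fixed by the choice of 23 and 24.

Step 18
Reactants: 25 protected heterochiral ester
Product: 26 target
Conditions: CF3CO2H/H2O (9:1), CH2Cl2, 0 °C to rt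
Reagents that add atoms: none
Why: Global acidolysis removes the acetonide of the acyl unit and the tert-butyl ester of the alkoxy unit in one operation; the linking ester and both lactones are stable to acid.

Compound list
1 | 4-isopropylcyclohexanone | CC(C)C1CCC(=O)CC1 | starting material
2 | rac-4-isopropylcyclohex-2-en-1-one ((R)-enantiomer drawn) | CC(C)[C@H]1CCC(=O)C=C1 | intermediate
3 | formaldehyde | C=O | starting material
4 | rac-2-(hydroxymethyl)-4-isopropylcyclohex-2-en-1-one | CC(C)[C@H]1CCC(=O)C(CO)=C1 | intermediate
5 | rac-2-[(tert-butyldimethylsilyloxy)methyl]-4-isopropylcyclohex-2-en-1-one | CC(C)[C@H]1CCC(=O)C(CO[Si](C)(C)C(C)(C)C)=C1 | intermediate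
6 | tert-butyl 2-(bromomethyl)acrylate | C=C(CBr)C(=O)OC(C)(C)C | starting material
7 | 1-[2-(tert-butoxycarbonyl)prop-2-en-1-yl]tetrahydrothiophenium bromide | C=C(C[S+]1CCCC1)C(=O)OC(C)(C)C.[Br-] | intermediate (not isolated)
8 | sulfonium ylide derived from 7 | C=C([CH-][S+]1CCCC1)C(=O)OC(C)(C)C | intermediate (not isolated)
9 | rac-tert-butyl 2-{1-[(tert-butyldimethylsilyloxy)methyl]-5-isopropyl-2-oxobicyclo[4.1.0]heptan-7-yl}acrylate; cyclopropane trans to isopropyl, acrylate exo (cis to CH2OSi and H6) | CC(C)[C@H]1CCC(=O)[C@]2(CO[Si](C)(C)C(C)(C)C)[C@@H](C(=C)C(=O)OC(C)(C)C)[C@H]12 | intermediate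
10 | (chloromethyl)(isopropoxy)dimethylsilane | CC(C)O[Si](C)(C)CCl | starting material
11 | (isopropoxydimethylsilyl)methylmagnesium chloride | CC(C)O[Si](C)(C)C[Mg]Cl | intermediate (not isolated)
12 | rac-tertiary alcohol: as 9, with C2 bearing OH (cis to C7) and CH2SiMe2(O-i-Pr) (trans to C7) | CC(C)[C@H]1CC[C@@](O)(C[Si](C)(C)OC(C)C)[C@]2(CO[Si](C)(C)C(C)(C)C)[C@@H](C(=C)C(=O)OC(C)(C)C)[C@H]12 | intermediate
13 | rac-diol: C2 bearing OH (cis to C7) and CH2OH | CC(C)[C@H]1CC[C@@](O)(CO)[C@]2(CO[Si](C)(C)C(C)(C)C)[C@@H](C(=C)C(=O)OC(C)(C)C)[C@H]12 | intermediate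
14 | rac-acetonide: 2,2-dimethyl-1,3-dioxolane spiro at C2 (ring O cis to C7), C1 CH2OTBS | CC(C)[C@H]1CC[C@]2(OC(C)(C)OC2)[C@]3(CO[Si](C)(C)C(C)(C)C)[C@@H](C(=C)C(=O)OC(C)(C)C)[C@H]13 | intermediate
15 | rac-primary alcohol: as 14, with C1 CH2OH | CC(C)[C@H]1CC[C@]2(OC(C)(C)OC2)[C@]3(CO)[C@@H](C(=C)C(=O)OC(C)(C)C)[C@H]13 | intermediate
16 | rac-vinylcyclopropyl aldehyde: as 14, with C1 CHO cis to the exo acrylate | CC(C)[C@H]1CC[C@]2(OC(C)(C)OC2)[C@]3(C=O)[C@@H](C(=C)C(=O)OC(C)(C)C)[C@H]13 | intermediate
17 | rac-tert-butyl 6-isopropyl-2',2'-dimethyl-5a,6,7,8-tetrahydro-3H-spiro[2-benzoxepine-9,4'-[1,3]dioxolane]-4-carboxylate; H5a cis to isopropyl | CC(C)[C@H]1CC[C@]2(OC(C)(C)OC2)C3=COCC(C(=O)OC(C)(C)C)=C[C@H]13 | intermediate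
18 | rac-1-oxo lactone from 17, cis-fused (H9a cis to H5a) | CC(C)[C@H]1CC[C@]2(OC(C)(C)OC2)[C@@H]3C(=O)OCC(C(=O)OC(C)(C)C)=C[C@H]13 | intermediate
19 | rac-1-oxo lactone, trans-fused (H9a trans to H5a; lactone carbonyl cis to the dioxolane CH2) | CC(C)[C@H]1CC[C@]2(OC(C)(C)OC2)[C@H]3C(=O)OCC(C(=O)OC(C)(C)C)=C[C@H]13 | intermediate
20 | (6R)-enantiomer of 19 (configuration of the acyl unit) | CC(C)[C@H]1CC[C@]2(OC(C)(C)OC2)[C@H]3C(=O)OCC(C(=O)OC(C)(C)C)=C[C@H]13 | intermediate
21 | (6S)-enantiomer of 19 (configuration of the alkoxy unit) | CC(C)[C@@H]1CC[C@@]2(OC(C)(C)OC2)[C@@H]3C(=O)OCC(C(=O)OC(C)(C)C)=C[C@@H]13 | intermediate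
22 | (5aS,6R,9S,9aS)-9-hydroxy-9-(hydroxymethyl)-6-isopropyl-1-oxo-1,3,5a,6,7,8,9,9a-octahydro-2-benzoxepine-4-carboxylic acid (hydroheptelidic acid) | CC(C)[C@H]1CC[C@@](O)(CO)[C@H]2C(=O)OCC(C(=O)O)=C[C@H]12 | intermediate
23 | acetonide of 22 with free carboxylic acid | CC(C)[C@H]1CC[C@]2(OC(C)(C)OC2)[C@H]3C(=O)OCC(C(=O)O)=C[C@H]13 | intermediate
24 | tert-butyl (5aR,6S,9R,9aR)-9-hydroxy-9-(hydroxymethyl)-6-isopropyl-1-oxo-1,3,5a,6,7,8,9,9a-octahydro-2-benzoxepine-4-carboxylate | CC(C)[C@@H]1CC[C@](O)(CO)[C@@H]2C(=O)OCC(C(=O)OC(C)(C)C)=C[C@@H]12 | intermediate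
25 | ester of acid 23 with the primary hydroxyl of 24 | CC(C)[C@H]1CC[C@]2(OC(C)(C)OC2)[C@H]3C(=O)OCC(C(=O)OC[C@@]4(O)CC[C@@H](C(C)C)[C@@H]5C=C(C(=O)OC(C)(C)C)COC(=O)[C@H]54)=C[C@H]13 | intermediate
26 | CNP0340505.1 | CC(C)[C@H]1CC[C@@](O)(CO)[C@H]2C(=O)OCC(C(=O)OC[C@@]3(O)CC[C@@H](C(C)C)[C@@H]4C=C(C(=O)O)COC(=O)[C@H]43)=C[C@H]12 | target

Total step count: 18 (17 reactions and one chromatographic resolution).
Longest linear sequence: 17 steps (steps 1–15, 17 and 18; step 16 is the side branch).

Steps most likely to fail

Step 10. The aldehyde–dihydrooxepine equilibrium may lie on the aldehyde side, or the enol ether may revert during isolation, so that 17 cannot be obtained as such. The fallback sets out from 16 and comes back at 18/19 before step 12. Aldehyde 16 is warmed in wet THF with pyridinium tosylate, so that whatever enol ether is present at equilibrium is hydrated as it forms and drained as the lactol F1, a hemiacetal that no longer takes part in the sigmatropic equilibrium. Oxidation of F1 with Ag2CO3 on Celite (Fétizon oxidation of a lactol) then gives the lactone epimers 18 and 19.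

Step 4. The ambident allylic ylide may attack through its terminal CH2, the ring closure may give exo and endo products together, and the 2-substituted enone may react slowly. The fallback sets out from 5 and comes back at 9. The cyclopropane is built with the non-ambident keto-stabilised sulfonium ylide made from tert-butyl bromopyruvate, tetrahydrothiophene and K2CO3, whose reversible Michael addition should funnel to the exo α-keto ester F2. The acrylate double bond is then made by Wittig methylenation of the activated α-keto ester carbonyl with Ph3P=CH2 at low temperature, the hindered ring ketone reacting more slowly, which gives 9.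

Step 5. Enolisation of the hindered ketone, or competing attack at the acrylate, may leave the addition incomplete. The fallback sets out from 9 and comes back at 13. The small methylene ylide from Me3S+ I− and KN(SiMe3)2 (THF, −10 °C) transfers CH2 to the ketone from the same face, anti to the cyclopropane, to give the spiro-epoxide F3. Hydroxide (NaOH, aqueous Me2SO, 60 °C) opens F3 at the unhindered CH2 by SN2 and leaves the tertiary C–O bond and its configuration intact, which gives diol 13.

Further compounds
F1 | step 10 | rac-lactol (1-hydroxy hemiacetal from hydration of 17; epimers at C1 and C9a) | CC(C)[C@H]1CC[C@]2(OC(C)(C)OC2)C3C(O)OCC(C(=O)OC(C)(C)C)=C[C@H]13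
F2 | step 4 | rac-tert-butyl 2-{1-[(tert-butyldimethylsilyloxy)methyl]-5-isopropyl-2-oxobicyclo[4.1.0]heptan-7-yl}-2-oxoacetate (exo) | CC(C)[C@H]1CCC(=O)[C@]2(CO[Si](C)(C)C(C)(C)C)[C@@H](C(=O)C(=O)OC(C)(C)C)[C@H]12
F3 | step 5 | rac-spiro-epoxide at C2 of 9 (epoxide O cis to C7, CH2 trans) | CC(C)[C@H]1CC[C@@]2(CO2)[C@]3(CO[Si](C)(C)C(C)(C)C)[C@@H](C(=C)C(=O)OC(C)(C)C)[C@H]13
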